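The constants used here were chosen freely, and the outcome is calculated.

Counting substrate. Every substrate charged stays counted in some form, one homo dimer as two, so the forms add up to the charge at every moment. The set-ups can differ in how much has left the substrate and in where it has gone.

| flask | substrate | coupling partner | capture agent | time | remark |
|---|---|---|---|---|---|
| autumn | 19 mM | 0.950 equiv | 1.90 mM | 40 s | a tube with plug flow, the mixed feed as stated, residence time 40 s |
| summer | 19 mM | 0.950 equiv (fed, over 32.0 s) | 1.90 mM | 40 s | a stirred flask in which coupling partner is dosed at a steady rate over 32.0 s without added volume, worked up at 40 s |
| noon | 19 mM | 0.950 equiv | 1.90 mM | 40 s | a closed flask charged with all of it at once and left for 40 s |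
| winter | 19 mM | 0.950 equiv | 1.90 mM |  | a single well-mixed tank run continuously and read at steady state, 40 s in it on average |

    substrate → intermediate A (k1 = 0.00781 s⁻¹)
    coupling partner + intermediate A ⇌ intermediate B (K2 = 96 M⁻¹, k2 = 1.41 M⁻¹ s⁻¹)
    intermediate B → side product A (k3 = 0.00631 s⁻¹)
    coupling partner + intermediate A → target (k4 = 14.4 M⁻¹ s⁻¹)
    intermediate B → intermediate C (k5 = 0.00539 s⁻¹)
    intermediate C → side product B (k6 = 0.00431 s⁻¹)
    intermediate B → side product B (k7 = 0.0229 s⁻¹)
    capture agent + intermediate C → trapped intermediate (k8 = 1.43 M⁻¹ s⁻¹)
    2 substrate → homo dimer (k9 = 3.55 × 10⁻⁴ M⁻¹ s⁻¹)

- a species is counted by the substrate in it: one homo dimer counts as two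
- a doubled species enters its step squared and goes two at a time
- the stated concentrations are those of everything mixed, before any reaction; amounts are the same in each set-up
- the feed brings no volume worth counting
- run time (autumn): 40 s

- the set-up with the highest amount of target at the outlet or at the end, in percent of the substrate put in ("none" if the first two lie within 2 percentage points) (autumn / summer / noon / winter / none)
- amount of target at the outlet or at the end, in percent of the substrate put in, autumn
- amount of target at the outlet or at the end, in percent of the substrate put in, summer
- amount of target at the outlet or at the end, in percent of the substrate put in, noon
- amount of target at the outlet or at the end, in percent of the substrate put in, winter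

The ladder. We place each time against the run of 40 s, in powers of ten. In autumn, with coupling partner as charged, intermediate A has a half-life of 2.7 s by the step to target alone, 1.17 decades below the run, so it turns over sooner than substrate does and we expect a small pool. Substrate's half-life by the first step alone is 89 s, 0.347 decades above the run, which makes this the rate-limiting step of autumn. Capture of intermediate C in autumn, with capture agent as charged, has a half-life of 4.3 min by that step alone, 0.810 decades above the run, so we set this step aside. At the start of autumn, substrate goes to intermediate A 580 times faster than to homo dimer, which is 2.76 decades, so we drop the dimer.

The clock. We keep 128 s as the substrate clock, the mean life of a substrate under the first step. The run lasts 0.312 clocks. So we reckon substrate left at 73.2 % in autumn's tube and noon's closed flask, which share one history, and at 76.2 % in winter's tank, with its 40 s on average.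

Our figures. Intermediate A leaves forward by two steps, and both carry coupling partner, so the dose cancels from their ratio. The step to target has the larger constant, so it takes 91.1 % of what leaves intermediate A forward, the selectivity of these two steps. With partner as charged, intermediate A waits 3.50 s on average. Allowing for that wait, we reckon 22.6 % target for autumn and noon, and 19.9 % for winter. Summer's partner arrives over 32.0 s, longer than intermediate A's half-life in autumn, so we expect summer under autumn, without a figure. Autumn and noon tie, so our answer is none.

The forecast. It says none, with autumn 22.3 %, summer 22.1 %, noon 22.3 % and winter 19.8 %, on the ground that “The tube and the closed flask are the same batch history”. Our autumn figure stands 0.30 percentage points above its number.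

The result. The best set-up comes out as none, with autumn 22.3 %, summer 22.1 %, noon 22.3 % and winter 19.8 %. Winter's tank holds substrate at 14.5 mM. Read at 2.5 min, the autumn flask has run 1.17 clocks, which gives 31.0 % substrate left. That flask holds 31.0 % substrate and 61.7 % target.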